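The route rests on opening dioxane ring B at the aryl–oxygen bond C8a–O1. On ring A, C8a lies ortho to the O4-bearing C4a and meta to C7. This is the position that carries bromine in 5-bromovanillin, whose phenol becomes O4 and whose methoxyl sits at C5. An Evans syn-aldol fixes C2 and C3 in the open chain. Copper-catalysed intramolecular O-arylation of the free C2 hydroxyl then closes ring B in one operation, with retention at both centres, so syn becomes trans-(2R,3R). The precursor is a (1R,2R)-2-(2-bromo-6-methoxyaryloxy)-1-arylpropan-1-ol carrying C7 as CH2OTBS, O9 as a trityl ether and ring C as its bis-MOM ether.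

Key step: step 10

**Numbering and abbreviations.**
- Ring positions: O1, C2 (aryl-bearing), C3 (bearing C9H2–O9), O4, C4a, C5 (OMe), C6, C7 (side chain), C8, C8a.
- Ring A is the benzo ring, ring B the dioxane ring, ring C the pendant aryl ring.
- ArA = 2-bromo-4-(tert-butyldimethylsilyloxymethyl)-6-methoxyphenyl.
- ArC = 3-methoxy-4,5-bis(methoxymethoxy)phenyl.
- Tr = triphenylmethyl.

**Design remark.** O9 stands β to O4 exactly as O1 does, so a free O9 would close an isomeric six-membered ring. A silyl ether on O9 could migrate to the C2 alkoxide under hot carbonate and expose that pathway. O9 therefore carries a trityl ether. It cannot migrate, it goes on selectively at the primary position, and it leaves in the final acid step together with the MOM groups.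

**Stereochemical check.**
- The target is trans-(2R,3R) with an E-enal.
- The (S)-auxiliary should give the (2S,3R) syn-aldol.
- Reduction of C=O to CH2OH changes only the descriptor of the aryloxy carbon, from S to R. This gives the (1R,2R) chain that maps onto (2R,3R).

**Assumption.** Compounds 1, 2, 7, 10 and 20 are purchased.

Step 1
Reactants: 1 5-bromovanillin; 2 methyl bromoacetate
Product: 3 methyl 2-(2-bromo-4-formyl-6-methoxyphenoxy)acetate
Conditions: K2CO3, DMF, 50 °C
Reagents that add atoms: none
Why: Williamson ether synthesis, in which the acidic phenoxide of 1 displaces bromide from the unhindered α-bromo ester by SN2 and no other nucleophilic site is present.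

Step 2
Reactants: 3 methyl 2-(2-bromo-4-formyl-6-methoxyphenoxy)acetate
Product: 4 methyl 2-[2-bromo-4-(hydroxymethyl)-6-methoxyphenoxy]acetate
Conditions: NaBH4 (0.5 equiv), MeOH/THF, 0 °C, short contact
Reagents that add atoms: none
Why: Chemoselective borohydride reduction, since at 0 °C the aryl aldehyde is reduced far faster than the methyl ester, and it brings C7 to the alcohol oxidation level that later keeps ring A electron-rich.

Step 3
Reactants: 4 methyl 2-[2-bromo-4-(hydroxymethyl)-6-methoxyphenoxy]acetate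
Product: 5 methyl 2-(ArA-oxy)acetate
Conditions: TBSCl, imidazole, DMF, rt
Reagents that add atoms: tert-butyldimethylsilyl chloride, CC(C)(C)[Si](C)(C)Cl
Why: Imidazole-promoted silylation of the primary benzylic alcohol, which is the only hydroxyl in 4.

Step 4
Reactants: 5 methyl 2-(ArA-oxy)acetate
Product: 6 2-(ArA-oxy)acetic acid
Conditions: LiOH, THF/H2O, 0 °C to rt; then cold dilute HCl to pH 3–4, EtOAc
Reagents that add atoms: lithium hydroxide, [Li+].[OH-]
Why: Saponification of an unhindered methyl ester, to which the alkyl silyl ether and the aryl bromide are inert, with brief cold acidification sparing the TBS group.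

Step 5
Reactants: 6 2-(ArA-oxy)acetic acid; 7 (S)-4-benzyl-2-oxazolidinone
Product: 9 (S)-4-benzyl-3-[(ArA-oxy)acetyl]oxazolidin-2-one, via mixed pivalic anhydride 8 (not isolated)
Conditions: PivCl, Et3N, THF, −20 to 0 °C; then 7, LiCl, rt
Reagents that add atoms: pivaloyl chloride, CC(C)(C)C(=O)Cl (its atoms appear only in 8)
Why: N-acylation through a mixed anhydride, in which the hindered pivaloyl carbonyl steers the lithium-activated carbamate nitrogen to the aryloxyacetyl carbonyl and the auxiliary stereocentre takes no part.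

Step 6
Reactants: 10 5-hydroxyvanillin
Product: 11 3-methoxy-4,5-bis(methoxymethoxy)benzaldehyde
Conditions: MOMCl (3 equiv), i-Pr2NEt, CH2Cl2, 0 °C to rt
Reagents that add atoms: chloromethyl methyl ether, COCCl
Why: Double O-alkylation of the catechol (MOM protection), giving acetal ethers that tolerate boron enolates, hydride, hot carbonate, fluoride and ylides yet leave under mild acid.

Step 7
Reactants: 9 (S)-4-benzyl-3-[(ArA-oxy)acetyl]oxazolidin-2-one; 11 3-methoxy-4,5-bis(methoxymethoxy)benzaldehyde
Product: 14 syn-aldol adduct (4S)-4-benzyl-3-[(2S,3R)-2-(ArA-oxy)-3-hydroxy-3-ArC-propanoyl]oxazolidin-2-one, via Z-boron enolate 12 (not isolated), via boron aldolate 13 (not isolated)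
Conditions: Bu2BOTf, Et3N, CH2Cl2, −78 to 0 °C; 11, −78 to 0 °C; pH 7 buffer, MeOH, 30% H2O2, 0 °C
Reagents that add atoms: dibutylboron triflate, CCCCB(CCCC)OS(=O)(=O)C(F)(F)F (its atoms appear only in 12 and 13)
Why: Evans syn-aldol reaction, in which soft enolisation gives the Z-enolate that reacts through a closed Zimmerman–Traxler chair with the auxiliary carbonyl opposed to the enolate C–O and the benzyl group shielding one face, so the (S)-auxiliary sets the aryloxy carbon (future C3) as 2S and the carbinol carbon (future C2) as 3R.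

Step 8
Reactants: 14 syn-aldol adduct
Product: 15 (1R,2R)-2-(ArA-oxy)-1-ArC-propane-1,3-diol
Conditions: LiBH4, MeOH (1 equiv), THF, 0 °C
Reagents that add atoms: none
Why: Reductive cleavage of the N-acyl oxazolidinone, in which hydride attacks the more electrophilic exocyclic carbonyl, the auxiliary is released intact and neither stereocentre is touched.

Step 9
Reactants: 15 (1R,2R)-2-(ArA-oxy)-1-ArC-propane-1,3-diol
Product: 16 (1R,2R)-2-(ArA-oxy)-1-ArC-3-(trityloxy)propan-1-ol
Conditions: TrCl, Et3N, DMAP (cat.), CH2Cl2, rt to 40 °C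
Reagents that add atoms: trityl chloride, ClC(c1ccccc1)(c1ccccc1)c1ccccc1
Why: Tritylation, an SN1-type etherification whose very bulky electrophile accepts only the primary O9 and leaves the hindered secondary benzylic hydroxyl free.

Step 10
Reactants: 16 (1R,2R)-2-(ArA-oxy)-1-ArC-3-(trityloxy)propan-1-ol
Product: 17 (2R,3R)-2-ArC-7-(tert-butyldimethylsilyloxymethyl)-5-methoxy-3-(trityloxymethyl)-2,3-dihydro-1,4-benzodioxine
Conditions: CuI (20 mol %), 3,4,7,8-tetramethyl-1,10-phenanthroline (40 mol %), Cs2CO3 (2 equiv), 4 Å MS, degassed toluene (0.05 M), 110 °C, Ar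
Reagents that add atoms: none
Why: Cs2CO3 deprotonates the C2 hydroxyl, the alkoxide binds the phenanthroline-ligated monovalent copper centre, the neighbouring C8a–Br bond adds oxidatively to give a seven-membered trivalent copper metallacycle, and C–O reductive elimination releases ring B and returns the catalyst. The closest known reaction type is the Ullmann-type copper-catalysed O-arylation of aliphatic alcohols, whose intramolecular form is an established entry to 2,3-dihydro-1,4-benzodioxines from 2-(2-halophenoxy)ethanols. The single ring closes in a 6-exo mode onto the sp2 carbon C8a, with the departing bromide outside the new ring. No stereocentre is created and neither the C2–O1 nor the C3–O4 bond is broken, so the syn (1R,2R) array of 16 passes with retention into the trans-(2R,3R) ring with ArC and CH2OTr both equatorial. The step needs O1 and not O9 to be arylated, which the non-migrating trityl ether on O9 secures. It also needs the O4–C4a ether to stay in place, which the electron-rich ring A secures because, with C7 at the alcohol oxidation level, no acceptor para to O4 can stabilise the spiro adduct of a Smiles rearrangement.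

Step 11
Reactants: 17 protected trans-benzodioxane
Product: 18 [(2R,3R)-2-ArC-5-methoxy-3-(trityloxymethyl)-2,3-dihydro-1,4-benzodioxin-7-yl]methanol
Conditions: TBAF, THF, 0 °C to rt
Reagents that add atoms: none
Why: Fluoride-driven desilylation, in which formation of the strong Si–F bond cleaves the one silyl ether while trityl and MOM ethers are inert.

Step 12
Reactants: 18 C7 benzylic alcohol
Product: 19 (2R,3R)-2-ArC-5-methoxy-3-(trityloxymethyl)-2,3-dihydro-1,4-benzodioxine-7-carbaldehyde
Conditions: activated MnO2 (excess), CH2Cl2, rt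
Reagents that add atoms: none
Why: MnO2 oxidation of a benzylic alcohol stops at the aldehyde, and with O9 tritylated no other hydroxyl is present.

Step 13
Reactants: 19 7-carbaldehyde; 20 (triphenylphosphoranylidene)acetaldehyde
Product: 21 (E)-3-[(2R,3R)-2-ArC-5-methoxy-3-(trityloxymethyl)-2,3-dihydro-1,4-benzodioxin-7-yl]prop-2-enal
Conditions: 20 (1.2 equiv), toluene, 85 °C
Reagents that add atoms: none
Why: Wittig olefination with a stabilised formyl ylide, whose reversible oxaphosphetane formation favours the E-alkene, while a small excess of ylide restrains a second homologation.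

Step 14
Reactants: 21 protected E-enal
Product: 22 target, (E)-3-[(2R,3R)-2-(3,4-dihydroxy-5-methoxyphenyl)-3-(hydroxymethyl)-5-methoxy-2,3-dihydro-1,4-benzodioxin-7-yl]prop-2-enal
Conditions: aq. HCl (3 M), THF, 40 °C, Ar
Reagents that add atoms: none
Why: Acid-catalysed hydrolysis of the two phenolic MOM acetals and SN1 solvolysis of the trityl ether proceed under the same mild aqueous conditions, in which the enal cannot be trapped as an acetal and the two alkyl–oxygen bonds of ring B should persist.

**Compound list**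

1 | 5-bromovanillin | COc1cc(C=O)cc(Br)c1O | starting material
2 | methyl bromoacetate | COC(=O)CBr | starting material
3 | methyl 2-(2-bromo-4-formyl-6-methoxyphenoxy)acetate | COC(=O)COc1c(Br)cc(C=O)cc1OC | intermediate
4 | methyl 2-[2-bromo-4-(hydroxymethyl)-6-methoxyphenoxy]acetate | COC(=O)COc1c(Br)cc(CO)cc1OC | intermediate
5 | methyl 2-[2-bromo-4-(tert-butyldimethylsilyloxymethyl)-6-methoxyphenoxy]acetate | COC(=O)COc1c(Br)cc(CO[Si](C)(C)C(C)(C)C)cc1OC | intermediate
6 | 2-[2-bromo-4-(tert-butyldimethylsilyloxymethyl)-6-methoxyphenoxy]acetic acid | OC(=O)COc1c(Br)cc(CO[Si](C)(C)C(C)(C)C)cc1OC | intermediate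
7 | (S)-4-benzyl-2-oxazolidinone | O=C1N[C@@H](Cc2ccccc2)CO1 | starting material
8 | mixed anhydride of 6 and pivalic acid (not isolated) | CC(C)(C)C(=O)OC(=O)COc1c(Br)cc(CO[Si](C)(C)C(C)(C)C)cc1OC | intermediate
9 | (S)-4-benzyl-3-{[2-bromo-4-(tert-butyldimethylsilyloxymethyl)-6-methoxyphenoxy]acetyl}oxazolidin-2-one | O=C(COc1c(Br)cc(CO[Si](C)(C)C(C)(C)C)cc1OC)N1C(=O)OC[C@@H]1Cc1ccccc1 | intermediate
10 | 5-hydroxyvanillin (3,4-dihydroxy-5-methoxybenzaldehyde) | COc1cc(C=O)cc(O)c1O | starting material
11 | 3-methoxy-4,5-bis(methoxymethoxy)benzaldehyde | COCOc1cc(C=O)cc(OC)c1OCOC | intermediate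
12 | (Z)-dibutylboron enolate of 9 (not isolated) | CCCCB(CCCC)O/C(=C\Oc1c(Br)cc(CO[Si](C)(C)C(C)(C)C)cc1OC)N1C(=O)OC[C@@H]1Cc1ccccc1 | intermediate
13 | dibutylboron aldolate of 14 (not isolated) | COc1cc(CO[Si](C)(C)C(C)(C)C)cc(Br)c1O[C@H](C(=O)N1C(=O)OC[C@@H]1Cc1ccccc1)[C@H](OB(CCCC)CCCC)c1cc(OC)c(OCOC)c(OCOC)c1 | intermediate
14 | (4S)-4-benzyl-3-[(2S,3R)-2-(ArA-oxy)-3-hydroxy-3-ArC-propanoyl]oxazolidin-2-one (syn-aldol) | COc1cc(CO[Si](C)(C)C(C)(C)C)cc(Br)c1O[C@H](C(=O)N1C(=O)OC[C@@H]1Cc1ccccc1)[C@H](O)c1cc(OC)c(OCOC)c(OCOC)c1 | intermediate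
15 | (1R,2R)-2-(ArA-oxy)-1-ArC-propane-1,3-diol | COc1cc(CO[Si](C)(C)C(C)(C)C)cc(Br)c1O[C@H](CO)[C@H](O)c1cc(OC)c(OCOC)c(OCOC)c1 | intermediate
16 | (1R,2R)-2-(ArA-oxy)-1-ArC-3-(trityloxy)propan-1-ol (key-step precursor) | COc1cc(CO[Si](C)(C)C(C)(C)C)cc(Br)c1O[C@H](COC(c1ccccc1)(c1ccccc1)c1ccccc1)[C@H](O)c1cc(OC)c(OCOC)c(OCOC)c1 | intermediate
17 | (2R,3R)-2-ArC-7-(tert-butyldimethylsilyloxymethyl)-5-methoxy-3-(trityloxymethyl)-2,3-dihydro-1,4-benzodioxine (key-step product) | COc1cc([C@H]2Oc3cc(CO[Si](C)(C)C(C)(C)C)cc(OC)c3O[C@@H]2COC(c2ccccc2)(c2ccccc2)c2ccccc2)cc(OCOC)c1OCOC | intermediate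
18 | [(2R,3R)-2-ArC-5-methoxy-3-(trityloxymethyl)-2,3-dihydro-1,4-benzodioxin-7-yl]methanol | COc1cc([C@H]2Oc3cc(CO)cc(OC)c3O[C@@H]2COC(c2ccccc2)(c2ccccc2)c2ccccc2)cc(OCOC)c1OCOC | intermediate
19 | (2R,3R)-2-ArC-5-methoxy-3-(trityloxymethyl)-2,3-dihydro-1,4-benzodioxine-7-carbaldehyde | COc1cc([C@H]2Oc3cc(C=O)cc(OC)c3O[C@@H]2COC(c2ccccc2)(c2ccccc2)c2ccccc2)cc(OCOC)c1OCOC | intermediate
20 | (triphenylphosphoranylidene)acetaldehyde | O=CC=P(c1ccccc1)(c1ccccc1)c1ccccc1 | starting material
21 | (E)-3-[(2R,3R)-2-ArC-5-methoxy-3-(trityloxymethyl)-2,3-dihydro-1,4-benzodioxin-7-yl]prop-2-enal | COc1cc([C@H]2Oc3cc(/C=C/C=O)cc(OC)c3O[C@@H]2COC(c2ccccc2)(c2ccccc2)c2ccccc2)cc(OCOC)c1OCOC | intermediate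
22 | (E)-3-[(2R,3R)-2-(3,4-dihydroxy-5-methoxyphenyl)-3-(hydroxymethyl)-5-methoxy-2,3-dihydro-1,4-benzodioxin-7-yl]prop-2-enal | COc1cc([C@H]2Oc3cc(/C=C/C=O)cc(OC)c3O[C@@H]2CO)cc(O)c1O | target

Total step count: 14. Longest linear sequence: 13 steps (steps 1–5 and 7–14).

**Steps most likely to fail**

**Step 10.**
- Risk: Oxidative addition into the electron-rich, ortho-substituted C8a–Br bond may be slow. Protodebromination, copper-mediated oxidation of the benzylic alcohol, or base-induced fragmentation of the β-aryloxy alkoxide could then compete at 110 °C.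
- Fallback: This reverses the polarity at C8a and sets out from 16. Miyaura borylation (Pd(dppf)Cl2, B2pin2, KOAc, dioxane, 85 °C) should give the aryl pinacol boronate F1. KHF2 in aqueous MeOH should convert it into the potassium aryltrifluoroborate F2. A Chan–Lam-type oxidative etherification (Cu(OAc)2, DMAP, 4 Å MS, O2, CH2Cl2, rt) should then join O1 to C8a at room temperature without strong base, again with retention. This comes back to the route at 17.

**Step 7.**
- Risk: Enolisation of the hindered aryloxyacetyl imide may be incomplete. Addition to the electron-rich aldehyde may be slow, retro-aldol may occur during work-up, a MOM group may be lost to the Lewis acid, or facial selectivity may erode.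
- Fallback: This replaces auxiliary control by catalyst control and sets out from 5 and 11. An unselective lithium aldol (LDA, THF, −78 °C) should give the β-hydroxy ester F3 as a stereoisomer mixture. Dess–Martin oxidation should give the configurationally labile β-keto ester F4. Noyori-type asymmetric transfer hydrogenation with dynamic kinetic resolution (RuCl(p-cymene)[(S,S)-TsDPEN], HCO2H/Et3N, 30 °C) is known to give syn products from α-alkoxy-β-keto esters. It should deliver the syn-(2S,3R) hydroxy ester F5, since the usual aryl-ketone sense of induction corresponds here to the R carbinol. LiBH4 reduction comes back to the route at 15.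

**Step 13.**
- Risk: Addition of the weakly nucleophilic formyl ylide to the electron-rich aldehyde may be sluggish. A second olefination of the product enal may erode the material.
- Fallback: This sets out from 19 and builds the enal stepwise. A Horner–Wadsworth–Emmons reaction under Masamune–Roush conditions (triethyl phosphonoacetate, LiCl, DBU, MeCN, rt) should give the ethyl (E)-cinnamate F6. DIBAL-H (CH2Cl2, −78 °C) should give the (E)-allylic alcohol F7. MnO2 in CH2Cl2 comes back to the route at 21.

Further compounds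
F1 | step 10 | (1R,2R)-2-[4-(tert-butyldimethylsilyloxymethyl)-2-methoxy-6-(4,4,5,5-tetramethyl-1,3,2-dioxaborolan-2-yl)phenoxy]-1-ArC-3-(trityloxy)propan-1-ol | COc1cc(CO[Si](C)(C)C(C)(C)C)cc(B2OC(C)(C)C(C)(C)O2)c1O[C@H](COC(c1ccccc1)(c1ccccc1)c1ccccc1)[C@H](O)c1cc(OC)c(OCOC)c(OCOC)c1
F2 | step 10 | potassium aryltrifluoroborate corresponding to F1 | COc1cc(CO[Si](C)(C)C(C)(C)C)cc([B-](F)(F)F)c1O[C@H](COC(c1ccccc1)(c1ccccc1)c1ccccc1)[C@H](O)c1cc(OC)c(OCOC)c(OCOC)c1.[K+]
F3 | step 7 | methyl 2-(ArA-oxy)-3-hydroxy-3-ArC-propanoate, stereoisomer mixture | COC(=O)C(Oc1c(Br)cc(CO[Si](C)(C)C(C)(C)C)cc1OC)C(O)c1cc(OC)c(OCOC)c(OCOC)c1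
F4 | step 7 | methyl 2-(ArA-oxy)-3-oxo-3-ArC-propanoate, racemic and configurationally labile | COC(=O)C(Oc1c(Br)cc(CO[Si](C)(C)C(C)(C)C)cc1OC)C(=O)c1cc(OC)c(OCOC)c(OCOC)c1
F5 | step 7 | methyl (2S,3R)-2-(ArA-oxy)-3-hydroxy-3-ArC-propanoate | COc1cc(CO[Si](C)(C)C(C)(C)C)cc(Br)c1O[C@H](C(=O)OC)[C@H](O)c1cc(OC)c(OCOC)c(OCOC)c1
F6 | step 13 | ethyl (E)-3-[(2R,3R)-2-ArC-5-methoxy-3-(trityloxymethyl)-2,3-dihydro-1,4-benzodioxin-7-yl]prop-2-enoate | COc1cc([C@H]2Oc3cc(/C=C/C(=O)OCC)cc(OC)c3O[C@@H]2COC(c2ccccc2)(c2ccccc2)c2ccccc2)cc(OCOC)c1OCOC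
F7 | step 13 | (E)-3-[(2R,3R)-2-ArC-5-methoxy-3-(trityloxymethyl)-2,3-dihydro-1,4-benzodioxin-7-yl]prop-2-en-1-ol | COc1cc([C@H]2Oc3cc(/C=C/CO)cc(OC)c3O[C@@H]2COC(c2ccccc2)(c2ccccc2)c2ccccc2)cc(OCOC)c1OCOC
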